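The route rests on closing ring C of the upper (robinetinidol) unit at the aryl ether bond O1–C8a. The precursor is an open-chain 1,3,3-triarylpropan-1-one: C2 is a ketone, C4 already carries ring A and C8 of a benzylated epigallocatechin, and C8a of ring A bears fluorine, ortho to C4a and meta to the C7 benzyloxy group. In one operation the Z-enolate oxygen displaces this fluoride and gives a 4-aryl-4H-chromene in which C4 is the only stereocentre of the new ring. Syn hydroboration of C2=C3, anti to the C4 aryl group, then sets C3 and C2 all-trans. C4 itself is set earlier by rhodium-catalysed asymmetric conjugate arylation.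

Key step: step 6

Remark: the target is read as robinetinidol-(4α→8)-epigallocatechin, (2R,3S,4S) in the upper unit (2,3-trans-3,4-trans) and (2R,3R) in the lower unit; flavan numbering (O1, C2–C4, C4a, C5–C8, C8a) is used throughout.

Step 1
Reactants: 1 (−)-epigallocatechin
Product: 2 hexa-O-benzyl-epigallocatechin
Conditions: BnBr (8 equiv), NaH (8 equiv), DMF, −20 °C → rt, argon
Reagents that add atoms: benzyl bromide, BrCc1ccccc1
Why: Williamson etherification of the five phenols and the C3 hydroxyl should proceed at low temperature under argon without touching the C2/C3 stereocentres of the flavan.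

Step 2
Reactants: 2 hexa-O-benzyl-epigallocatechin
Product: 3 8-bromo-hexa-O-benzyl-epigallocatechin
Conditions: NBS (1.0 equiv), CH2Cl2, −40 °C → rt
Reagents that add atoms: N-bromosuccinimide, O=C1CCC(=O)N1Br
Why: Electrophilic aromatic bromination of per-O-benzylated flavan-3-ols should occur selectively at C8, the position flanked by O1 and the C7 ether.

Step 3
Reactants: 3 8-bromo-hexa-O-benzyl-epigallocatechin
Product: 5 hexa-O-benzyl-epigallocatechin-8-carbaldehyde, via aryllithium 4 (not isolated)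
Conditions: n-BuLi (1.1 equiv), THF, −78 °C; then DMF, −78 → 0 °C; H2O
Reagents that add atoms: N,N-dimethylformamide, CN(C)C=O
Why: Bromine–lithium exchange at −78 °C should outrun deprotonation of the benzyl ethers, and formylation of the aryllithium with DMF (Bouveault-type) gives the aldehyde.

Step 4
Reactants: 5 hexa-O-benzyl-epigallocatechin-8-carbaldehyde; 6 1-[3,4,5-tris(benzyloxy)phenyl]ethan-1-one
Product: 7 (E)-3-(hexa-O-benzyl-epigallocatechin-8-yl)-1-[3,4,5-tris(benzyloxy)phenyl]prop-2-en-1-one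
Conditions: KOH (aq., 3 equiv), EtOH/THF 1:1, rt → 40 °C
Reagents that add atoms: none
Why: Claisen–Schmidt condensation of a non-enolisable aldehyde with a methyl ketone should give the thermodynamically favoured E-enone.

Step 5
Reactants: 7 the E-enone; 8 [4-(benzyloxy)-2-fluorophenyl]boronic acid (3 equiv)
Product: 9 (3R)-3-[4-(benzyloxy)-2-fluorophenyl]-3-(hexa-O-benzyl-epigallocatechin-8-yl)-1-[3,4,5-tris(benzyloxy)phenyl]propan-1-one
Conditions: [RhCl(C2H4)2]2 (2.5 mol%), (R,R)-Ph-bod* [(1R,4R)-2,5-diphenylbicyclo[2.2.2]octa-2,5-diene, 5.5 mol%], KOH (0.5 equiv), 1,4-dioxane/H2O 10:1, 50 °C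
Reagents that add atoms: none
Why: Rhodium-catalysed asymmetric 1,4-addition of an arylboronic acid (Hayashi–Miyaura reaction) should work because the aryl–rhodium species inserts into the enone and the rhodium enolate is hydrolysed; the chiral diene is chosen to deliver the aryl group to the Re face of the β-carbon, which creates the (R)-centre that becomes C4 (S) of the target under catalyst control (the sense is assigned by analogy with acyclic E-enones, and the antipodal ligand is at hand if the opposite face is delivered).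

Step 6
Reactants: 9 the (3R)-ketone
Product: 11 (4S)-7-(benzyloxy)-4-(hexa-O-benzyl-epigallocatechin-8-yl)-2-[3,4,5-tris(benzyloxy)phenyl]-4H-chromene, via potassium Z-enolate 10 (not isolated)
Conditions: KN(SiMe3)2 (1.05 equiv), 18-crown-6 (1.1 equiv), THF, 0 °C; then DMSO, 90 °C, argon
Reagents that add atoms: none
Why: Deprotonation at C3, the only enolisable position, gives the potassium Z-enolate 10, whose oxygen attacks C8a of ring A ipso to fluorine and expels fluoride through a Meisenheimer-type transition state (intramolecular SNAr O-arylation of an enolate). The closest known reaction types are the alkoxide SNAr pyran closure of fluoroarenes used for flavan-3-ols and the enolate O-arylation step of tandem SN2–SNAr syntheses of 4H-chromenes and of benzofurans from ortho-fluoroaryl ketones. Ring C closes in a 6-exo mode at the arene carbon with the enolate C2=C3 bond inside the new ring (6-(enolendo)-exo-trig). No stereocentre is formed: C4 is not acidic under one equivalent of base and is carried through unchanged, while C2 and C3 are deliberately left as an enol ether for step 7. The step needs O- over C-arylation and a productive enolate geometry: C-attack would give a four-membered ring, and the Z-enolate expected for an aryl alkyl ketone holds the oxygen cis to C4. The fluorine at C8a is the only halogen in the molecule and is activated inductively, without resonance donation, by the meta C7 benzyloxy group.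

Step 7
Reactants: 11 the 4H-chromene
Product: 13 (2R,3S,4S)-7-(benzyloxy)-4-(hexa-O-benzyl-epigallocatechin-8-yl)-2-[3,4,5-tris(benzyloxy)phenyl]chroman-3-ol, via C3-borane 12 (not isolated)
Conditions: BH3·THF (4 equiv), THF, 0 °C → rt; then NaOH (3 M aq.), H2O2 (30%), 0 °C → rt
Reagents that add atoms: hydrogen peroxide, OO (borane, B, adds boron only to intermediate 12)
Why: Hydroboration–oxidation of the 2-aryl enol ether should place boron at C3 and hydrogen at C2 in a syn addition from the face opposite the C4 aryl group, and oxidation with retention then gives the 2,3-trans-3,4-trans alcohol, so C3 (S) and C2 (R) are both set by C4.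

Step 8
Reactants: 13 the deca-O-benzyl dimer
Product: 14 robinetinidol-(4α→8)-epigallocatechin (CNP0275321.3)
Conditions: H2 (1 atm), Pd(OH)2/C (20 wt%), THF/MeOH/H2O 20:20:1, rt; filtration under argon
Reagents that add atoms: none
Why: Hydrogenolysis of the ten benzyl ethers under neutral conditions should leave the C4–C8 interflavan bond, the C2–O1 bonds and all five stereocentres untouched.

Compound list
1 | (−)-epigallocatechin, (2R,3R)-2-(3,4,5-trihydroxyphenyl)chromane-3,5,7-triol | Oc1cc(O)c2c(c1)O[C@H](c1cc(O)c(O)c(O)c1)[C@H](O)C2 | starting material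
2 | hexa-O-benzyl-epigallocatechin, (2R,3R)-3,5,7-tris(benzyloxy)-2-[3,4,5-tris(benzyloxy)phenyl]chromane | c1c(OCc2ccccc2)cc(OCc2ccccc2)c2c1O[C@H](c1cc(OCc3ccccc3)c(OCc3ccccc3)c(OCc3ccccc3)c1)[C@H](OCc1ccccc1)C2 | intermediate
3 | (2R,3R)-8-bromo-hexa-O-benzyl-epigallocatechin | Brc1c(OCc2ccccc2)cc(OCc2ccccc2)c2c1O[C@H](c1cc(OCc3ccccc3)c(OCc3ccccc3)c(OCc3ccccc3)c1)[C@H](OCc1ccccc1)C2 | intermediate
4 | (2R,3R)-8-lithio-hexa-O-benzyl-epigallocatechin | [Li]c1c(OCc2ccccc2)cc(OCc2ccccc2)c2c1O[C@H](c1cc(OCc3ccccc3)c(OCc3ccccc3)c(OCc3ccccc3)c1)[C@H](OCc1ccccc1)C2 | intermediate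
5 | (2R,3R)-hexa-O-benzyl-epigallocatechin-8-carbaldehyde | O=Cc1c(OCc2ccccc2)cc(OCc2ccccc2)c2c1O[C@H](c1cc(OCc3ccccc3)c(OCc3ccccc3)c(OCc3ccccc3)c1)[C@H](OCc1ccccc1)C2 | intermediate
6 | 1-[3,4,5-tris(benzyloxy)phenyl]ethan-1-one | CC(=O)c1cc(OCc2ccccc2)c(OCc2ccccc2)c(OCc2ccccc2)c1 | starting material
7 | (E)-3-[(2R,3R)-hexa-O-benzyl-epigallocatechin-8-yl]-1-[3,4,5-tris(benzyloxy)phenyl]prop-2-en-1-one | O=C(c1cc(OCc2ccccc2)c(OCc2ccccc2)c(OCc2ccccc2)c1)/C=C/c1c(OCc2ccccc2)cc(OCc2ccccc2)c2c1O[C@H](c1cc(OCc3ccccc3)c(OCc3ccccc3)c(OCc3ccccc3)c1)[C@H](OCc1ccccc1)C2 | intermediate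
8 | [4-(benzyloxy)-2-fluorophenyl]boronic acid | OB(O)c1ccc(OCc2ccccc2)cc1F | starting material
9 | (3R)-3-[4-(benzyloxy)-2-fluorophenyl]-3-[(2R,3R)-hexa-O-benzyl-epigallocatechin-8-yl]-1-[3,4,5-tris(benzyloxy)phenyl]propan-1-one | O=C(c1cc(OCc2ccccc2)c(OCc2ccccc2)c(OCc2ccccc2)c1)C[C@@H](c1ccc(OCc2ccccc2)cc1F)c1c(OCc2ccccc2)cc(OCc2ccccc2)c2c1O[C@H](c1cc(OCc3ccccc3)c(OCc3ccccc3)c(OCc3ccccc3)c1)[C@H](OCc1ccccc1)C2 | intermediate
10 | potassium (Z)-enolate of 9 (O cis to C4, C4 unchanged) | [K+].[O-]/C(c1cc(OCc2ccccc2)c(OCc2ccccc2)c(OCc2ccccc2)c1)=C\[C@@H](c1ccc(OCc2ccccc2)cc1F)c1c(OCc2ccccc2)cc(OCc2ccccc2)c2c1O[C@H](c1cc(OCc3ccccc3)c(OCc3ccccc3)c(OCc3ccccc3)c1)[C@H](OCc1ccccc1)C2 | intermediate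
11 | (4S)-7-(benzyloxy)-4-[(2R,3R)-hexa-O-benzyl-epigallocatechin-8-yl]-2-[3,4,5-tris(benzyloxy)phenyl]-4H-chromene | C(c1ccccc1)Oc1ccc2c(c1)OC(c1cc(OCc3ccccc3)c(OCc3ccccc3)c(OCc3ccccc3)c1)=C[C@@H]2c1c(OCc2ccccc2)cc(OCc2ccccc2)c2c1O[C@H](c1cc(OCc3ccccc3)c(OCc3ccccc3)c(OCc3ccccc3)c1)[C@H](OCc1ccccc1)C2 | intermediate
12 | (2S,3S,4S)-3-boranyl-7-(benzyloxy)-4-[(2R,3R)-hexa-O-benzyl-epigallocatechin-8-yl]-2-[3,4,5-tris(benzyloxy)phenyl]chromane (2,3-trans-3,4-trans) | C(c1ccccc1)Oc1ccc2c(c1)O[C@H](c1cc(OCc3ccccc3)c(OCc3ccccc3)c(OCc3ccccc3)c1)[C@@H](B)[C@@H]2c1c(OCc2ccccc2)cc(OCc2ccccc2)c2c1O[C@H](c1cc(OCc3ccccc3)c(OCc3ccccc3)c(OCc3ccccc3)c1)[C@H](OCc1ccccc1)C2 | intermediate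
13 | (2R,3S,4S)-7-(benzyloxy)-4-[(2R,3R)-hexa-O-benzyl-epigallocatechin-8-yl]-2-[3,4,5-tris(benzyloxy)phenyl]chroman-3-ol | C(c1ccccc1)Oc1ccc2c(c1)O[C@H](c1cc(OCc3ccccc3)c(OCc3ccccc3)c(OCc3ccccc3)c1)[C@@H](O)[C@@H]2c1c(OCc2ccccc2)cc(OCc2ccccc2)c2c1O[C@H](c1cc(OCc3ccccc3)c(OCc3ccccc3)c(OCc3ccccc3)c1)[C@H](OCc1ccccc1)C2 | intermediate
14 | robinetinidol-(4α→8)-epigallocatechin (CNP0275321.3), upper unit (2R,3S,4S), lower unit (2R,3R) | Oc1ccc2c(c1)O[C@H](c1cc(O)c(O)c(O)c1)[C@@H](O)[C@@H]2c1c(O)cc(O)c2c1O[C@H](c1cc(O)c(O)c(O)c1)[C@H](O)C2 | target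

Total step count: 8. Longest linear sequence: 8 steps (1 → 14); compounds 6 and 8 are purchased.

Steps most likely to fail

Step 6 (key step). The fluoride at C8a is activated only inductively, so displacement by the enolate oxygen may be too slow, and prolonged heating of the enolate may then cause decomposition or loss of configurational integrity at C4. The fallback replaces SNAr by a copper-catalysed coupling of an aryl bromide. It sets out from enone 7. 1-(Benzyloxy)-3-bromobenzene is iodinated para to the ether (NIS, cat. CF3CO2H, MeCN) to 4-(benzyloxy)-2-bromo-1-iodobenzene F1. Iodine–magnesium exchange and borylation (iPrMgCl·LiCl, THF, −20 °C; B(OMe)3; aq. HCl) give [4-(benzyloxy)-2-bromophenyl]boronic acid F2. Addition of F2 to 7 under the conditions of step 5 should give the bromo analogue of 9, (3R)-3-[4-(benzyloxy)-2-bromophenyl]-3-(hexa-O-benzyl-epigallocatechin-8-yl)-1-[3,4,5-tris(benzyloxy)phenyl]propan-1-one F3. Ullmann-type intramolecular O-arylation of its enolate (CuI 10 mol%, 1,10-phenanthroline 20 mol%, Cs2CO3, toluene, 110 °C) forms the same O1–C8a bond and returns to chromene 11.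

Step 5. Insertion at the β-carbon, which is hindered and electron-rich because of the two ortho oxygen substituents of the flavan ring, may be slow, so that protodeboronation of 8 competes; the facial selectivity may also be insufficient. The fallback builds the C4–C8 bond by a cationic route and sets out from 2. Claisen–Schmidt condensation of 4-(benzyloxy)-2-fluorobenzaldehyde with 6 gives (E)-3-[4-(benzyloxy)-2-fluorophenyl]-1-[3,4,5-tris(benzyloxy)phenyl]prop-2-en-1-one F4. Lewis-acid-mediated conjugate Friedel–Crafts alkylation of 2 at its nucleophilic C8 with F4 (Sc(OTf)3 or BF3·OEt2, CH2Cl2, −20 °C → rt) should give 9 together with its (3S)-epimer F5. The two are diastereomers because the flavan unit is enantiopure, so chromatography returns pure 9. This fallback is not stereoselective at C4 and costs about half of the material, but it also makes steps 2 to 4 unnecessary.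

Step 7. Addition of borane to the hindered trisubstituted enol ether may be slow, the C3-borane may lose the aryloxy group by β-elimination (opening of ring C), or the facial discrimination may be incomplete. The fallback sets out from 11 and uses copper-catalysed protoboration (CuCl 5 mol%, Xantphos 5 mol%, NaOtBu 10 mol%, B2pin2, MeOH, THF, rt → 40 °C). Syn addition of Cu–B with boron at C3, anti to the C4 aryl group, and protonation at C2 should give the isolable (2S,3S,4S)-3-(pinacolatoboryl)flavan F6. Oxidation with NaBO3·4H2O (THF/H2O, rt) then proceeds with retention and returns to 13.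

Further compounds
F1 | step 6 | 4-(benzyloxy)-2-bromo-1-iodobenzene | Ic1ccc(OCc2ccccc2)cc1Br
F2 | step 6 | [4-(benzyloxy)-2-bromophenyl]boronic acid | OB(O)c1ccc(OCc2ccccc2)cc1Br
F3 | step 6 | (3R)-3-[4-(benzyloxy)-2-bromophenyl]-3-[(2R,3R)-hexa-O-benzyl-epigallocatechin-8-yl]-1-[3,4,5-tris(benzyloxy)phenyl]propan-1-one | O=C(c1cc(OCc2ccccc2)c(OCc2ccccc2)c(OCc2ccccc2)c1)C[C@@H](c1ccc(OCc2ccccc2)cc1Br)c1c(OCc2ccccc2)cc(OCc2ccccc2)c2c1O[C@H](c1cc(OCc3ccccc3)c(OCc3ccccc3)c(OCc3ccccc3)c1)[C@H](OCc1ccccc1)C2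
F4 | step 5 | (E)-3-[4-(benzyloxy)-2-fluorophenyl]-1-[3,4,5-tris(benzyloxy)phenyl]prop-2-en-1-one | O=C(c1cc(OCc2ccccc2)c(OCc2ccccc2)c(OCc2ccccc2)c1)/C=C/c1ccc(OCc2ccccc2)cc1F
F5 | step 5 | (3S)-3-[4-(benzyloxy)-2-fluorophenyl]-3-[(2R,3R)-hexa-O-benzyl-epigallocatechin-8-yl]-1-[3,4,5-tris(benzyloxy)phenyl]propan-1-one | O=C(c1cc(OCc2ccccc2)c(OCc2ccccc2)c(OCc2ccccc2)c1)C[C@H](c1ccc(OCc2ccccc2)cc1F)c1c(OCc2ccccc2)cc(OCc2ccccc2)c2c1O[C@H](c1cc(OCc3ccccc3)c(OCc3ccccc3)c(OCc3ccccc3)c1)[C@H](OCc1ccccc1)C2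
F6 | step 7 | (2S,3S,4S)-7-(benzyloxy)-4-[(2R,3R)-hexa-O-benzyl-epigallocatechin-8-yl]-3-(4,4,5,5-tetramethyl-1,3,2-dioxaborolan-2-yl)-2-[3,4,5-tris(benzyloxy)phenyl]chromane | C(c1ccccc1)Oc1ccc2c(c1)O[C@H](c1cc(OCc3ccccc3)c(OCc3ccccc3)c(OCc3ccccc3)c1)[C@@H](B1OC(C)(C)C(C)(C)O1)[C@@H]2c1c(OCc2ccccc2)cc(OCc2ccccc2)c2c1O[C@H](c1cc(OCc3ccccc3)c(OCc3ccccc3)c(OCc3ccccc3)c1)[C@H](OCc1ccccc1)C2
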